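**Strategy.** The plan rests on closing ring C of the epigallocatechin (lower) unit at its aryl ether bond O1–C8a. An open-chain (1R,2R)-1,3-diarylpropanol that carries bromine at the future C8 is treated with LiTMP: the aryne C8≡C8a forms, the benzylic alkoxide adds to C8a, and the C8 anion is protonated, so a 2,3-cis flavan results in one operation. The step exploits the 1,3,5-trioxygenated ring A: C8a–O lies meta to both ether oxygens, beyond electrophilic chemistry, while the neighbouring C8 is brominated easily and later carries the interflavan bond. The epiafzelechin unit is made alike from the same aldehyde, activated at C4 and joined 4β→8.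

Key step: step 7

Assumption: the target is read as epiafzelechin-(4β→8)-epigallocatechin (upper unit 2R,3R,4R; lower unit 2R,3R; flavan numbering throughout), and 1,2,3-tris(benzyloxy)-5-bromobenzene (9) is taken as purchasable (otherwise one Williamson step from 5-bromopyrogallol).

**Step 1**
Reactants: 1 4,6-dibromobenzene-1,3-diol
Product: 2 1,5-bis(benzyloxy)-2,4-dibromobenzene
Conditions: BnBr (2.3 equiv), K2CO3, DMF, 60 °C
Reagents that add atoms: benzyl bromide BrCc1ccccc1
Why: Williamson ether synthesis should cap both phenols; no stereocenter is involved.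

**Step 2**
Reactants: 2 1,5-bis(benzyloxy)-2,4-dibromobenzene; 3 (R)-2-[(trityloxy)methyl]oxirane
Product: 5 (R)-1-[2,4-bis(benzyloxy)-5-bromophenyl]-3-(trityloxy)propan-2-ol, via 2,4-bis(benzyloxy)-5-bromophenyllithium 4 (not isolated)
Conditions: n-BuLi (1.0 equiv), THF, −78 °C; then 3, BF3·OEt2, −78 °C; aq. NH4Cl
Reagents that add atoms: none
Why: One equivalent of n-BuLi should exchange one of the two equivalent bromines (bromine–lithium exchange), and the BF3-assisted SN2 opening of the epoxide at its CH2 terminus leaves the stereocenter of 3 untouched, so 5 is (R).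

**Step 3**
Reactants: 5 (R)-1-[2,4-bis(benzyloxy)-5-bromophenyl]-3-(trityloxy)propan-2-ol
Product: 6 (R)-1,5-bis(benzyloxy)-2-[2-(benzyloxy)-3-(trityloxy)propyl]-4-bromobenzene
Conditions: NaH, BnBr, Bu4NI (cat.), THF/DMF, 0 °C to rt
Reagents that add atoms: benzyl bromide BrCc1ccccc1
Why: Williamson etherification of the secondary alkoxide installs the non-migrating benzyl cap on the future C3 oxygen without touching the stereocenter.

**Step 4**
Reactants: 6 (R)-1,5-bis(benzyloxy)-2-[2-(benzyloxy)-3-(trityloxy)propyl]-4-bromobenzene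
Product: 7 (R)-2-(benzyloxy)-3-[2,4-bis(benzyloxy)-5-bromophenyl]propan-1-ol
Conditions: TsOH·H2O (cat.), MeOH/CH2Cl2, rt
Reagents that add atoms: none
Why: Acid-catalysed solvolysis of the trityl ether (SN1 through the trityl cation) should free the primary alcohol while benzyl ethers and the aryl bromide survive.

**Step 5**
Reactants: 7 (R)-2-(benzyloxy)-3-[2,4-bis(benzyloxy)-5-bromophenyl]propan-1-ol
Product: 8 (R)-2-(benzyloxy)-3-[2,4-bis(benzyloxy)-5-bromophenyl]propanal
Conditions: Dess–Martin periodinane, CH2Cl2, 0 °C to rt; used crude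
Reagents that add atoms: none
Why: Dess–Martin oxidation is non-basic, so the α-benzyloxy stereocenter should be retained in the aldehyde.

**Step 6**
Reactants: 8 (R)-2-(benzyloxy)-3-[2,4-bis(benzyloxy)-5-bromophenyl]propanal; 9 1,2,3-tris(benzyloxy)-5-bromobenzene
Product: 11 (1R,2R)-2-(benzyloxy)-3-[2,4-bis(benzyloxy)-5-bromophenyl]-1-[3,4,5-tris(benzyloxy)phenyl]propan-1-ol, via [3,4,5-tris(benzyloxy)phenyl]magnesium bromide 10 (not isolated)
Conditions: Mg, THF (9 to 10); 8, MgBr2·OEt2, CH2Cl2, −78 °C, then 10; aq. NH4Cl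
Reagents that add atoms: none
Why: Grignard addition under Cram chelation control (magnesium bridging C=O and the α-benzyloxy oxygen) should deliver the aryl group to the face anti to the CH2Ar substituent, setting C1 as R and giving the syn (1R,2R) alcohol with the benzylic OH free.

**Step 7**
Reactants: 11 (1R,2R)-2-(benzyloxy)-3-[2,4-bis(benzyloxy)-5-bromophenyl]-1-[3,4,5-tris(benzyloxy)phenyl]propan-1-ol
Product: 14 (2R,3R)-3,5,7-tris(benzyloxy)-2-[3,4,5-tris(benzyloxy)phenyl]chromane, via aryne lithium alkoxide 12 (not isolated), via 8-lithiochromane 13 (not isolated)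
Conditions: LiTMP (4 equiv, from 2,2,6,6-tetramethylpiperidine and n-BuLi), THF, −78 °C to 0 °C; aq. NH4Cl
Reagents that add atoms: none
Why: LiTMP first forms the lithium alkoxide and then removes the only hydrogen ortho to bromine (the future C8a–H); loss of LiBr gives the 3,5-bis(benzyloxy)aryne 12 with its triple bond between the future C8 and C8a, the C1 alkoxide adds to C8a, and the resulting aryllithium 13 is protonated on work-up. The closest known reaction type is the base-induced aryne ring closure by a tethered heteroatom nucleophile (cine substitution), together with the known generation of 3,5-dialkoxybenzynes from 4-bromoresorcinol diethers and lithium amides. Ring C closes in the 6-exo-dig mode onto the in-plane π bond of the aryne. No stereocenter is formed: the C–O bonds at C1 and C2 of 11 are not broken, so the (1R,2R)-syn arrangement is carried unchanged into the 2,3-cis (2R,3R) flavan. The step needs O-attack at C8a only, and two features secure it: the three-atom tether from C4a can reach C8a but not C8, and the C7 benzyloxy group beside the triple bond stabilises the negative charge developing at C8 (which ends flanked by two oxygens), so tether and aryne polarisation point the same way. Chemoselectivity rests on the benzyl cap on the C2 oxygen of 11, which excludes the competing 5-exo closure to a dihydrobenzofuran, and on the bulk of the amide, which keeps it from adding to the aryne; lithiation at C6–H between the two benzyloxy groups is unproductive and is covered by excess base.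

**Step 8**
Reactants: 8 (R)-2-(benzyloxy)-3-[2,4-bis(benzyloxy)-5-bromophenyl]propanal; 15 [4-(benzyloxy)phenyl]magnesium bromide
Product: 16 (1R,2R)-2-(benzyloxy)-1-[4-(benzyloxy)phenyl]-3-[2,4-bis(benzyloxy)-5-bromophenyl]propan-1-ol
Conditions: 8, MgBr2·OEt2, CH2Cl2, −78 °C, then 15 (THF solution); aq. NH4Cl
Reagents that add atoms: none
Why: The same chelation-controlled Grignard addition as in step 6 should set C1 as R, anti to the CH2Ar group of the magnesium chelate.

**Step 9**
Reactants: 16 (1R,2R)-2-(benzyloxy)-1-[4-(benzyloxy)phenyl]-3-[2,4-bis(benzyloxy)-5-bromophenyl]propan-1-ol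
Product: 19 (2R,3R)-3,5,7-tris(benzyloxy)-2-[4-(benzyloxy)phenyl]chromane, via aryne lithium alkoxide 17 (not isolated), via 8-lithiochromane 18 (not isolated)
Conditions: LiTMP (4 equiv, from 2,2,6,6-tetramethylpiperidine and n-BuLi), THF, −78 °C to 0 °C; aq. NH4Cl
Reagents that add atoms: none
Why: The base-induced aryne ring closure of step 7 is repeated on the upper-unit precursor; no stereocenter is formed and the syn alcohol maps onto the 2,3-cis flavan.

**Step 10**
Reactants: 19 (2R,3R)-3,5,7-tris(benzyloxy)-2-[4-(benzyloxy)phenyl]chromane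
Product: 20 4β-(2-ethoxyethoxy) derivative of 19 (C4 ether trans to the C3 benzyloxy and C2 aryl groups)
Conditions: DDQ (2 equiv), 2-ethoxyethanol, CH2Cl2, rt
Reagents that add atoms: 2-ethoxyethanol CCOCCO
Why: DDQ benzylic oxidation (hydride abstraction at C4, made hydridic by ring A) gives a cation that the alcohol should capture on the β face, anti to the α-disposed C2 aryl and C3 benzyloxy groups.

**Step 11**
Reactants: 20 4β-(2-ethoxyethoxy) derivative of 19; 14 (2R,3R)-3,5,7-tris(benzyloxy)-2-[3,4,5-tris(benzyloxy)phenyl]chromane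
Product: 21 (2R,3R,4R)-3,5,7-tris(benzyloxy)-2-[4-(benzyloxy)phenyl]-4-{(2R,3R)-3,5,7-tris(benzyloxy)-2-[3,4,5-tris(benzyloxy)phenyl]chroman-8-yl}chromane
Conditions: 14 (2 equiv), TMSOTf (cat.), CH2Cl2, −78 °C
Reagents that add atoms: none
Why: Lewis-acid ionisation of the C4 ether gives the ring-A-stabilised benzylic cation, and Friedel–Crafts alkylation by C8 of 14 (less hindered than C6) should occur on the β face, anti to the C2 aryl and C3 benzyloxy groups, setting C4 as R (4β).

**Step 12**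
Reactants: 21 deca-O-benzyl epiafzelechin-(4β→8)-epigallocatechin
Product: 22 (2R,3R,4R)-2-(4-hydroxyphenyl)-4-[(2R,3R)-3,5,7-trihydroxy-2-(3,4,5-trihydroxyphenyl)-3,4-dihydro-2H-chromen-8-yl]-3,4-dihydro-2H-chromene-3,5,7-triol
Conditions: H2 (1 atm), Pd(OH)2/C, THF/MeOH/H2O, rt
Reagents that add atoms: none
Why: Catalytic hydrogenolysis should cleave all ten benzyl ethers under neutral conditions that leave the interflavan bond and the five stereocenters untouched.

**Compound list**
1 | 4,6-dibromobenzene-1,3-diol | Oc1cc(O)c(Br)cc1Br | starting material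
2 | 1,5-bis(benzyloxy)-2,4-dibromobenzene | Brc1cc(Br)c(OCc2ccccc2)cc1OCc1ccccc1 | intermediate
3 | (R)-2-[(trityloxy)methyl]oxirane ((R)-glycidyl trityl ether) | C1O[C@H]1COC(c1ccccc1)(c1ccccc1)c1ccccc1 | starting material
4 | 2,4-bis(benzyloxy)-5-bromophenyllithium | [Li]c1cc(Br)c(OCc2ccccc2)cc1OCc1ccccc1 | intermediate
5 | (R)-1-[2,4-bis(benzyloxy)-5-bromophenyl]-3-(trityloxy)propan-2-ol | O[C@H](Cc1cc(Br)c(OCc2ccccc2)cc1OCc1ccccc1)COC(c1ccccc1)(c1ccccc1)c1ccccc1 | intermediate
6 | (R)-1,5-bis(benzyloxy)-2-[2-(benzyloxy)-3-(trityloxy)propyl]-4-bromobenzene | c1ccccc1CO[C@H](Cc1cc(Br)c(OCc2ccccc2)cc1OCc1ccccc1)COC(c1ccccc1)(c1ccccc1)c1ccccc1 | intermediate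
7 | (R)-2-(benzyloxy)-3-[2,4-bis(benzyloxy)-5-bromophenyl]propan-1-ol | c1ccccc1CO[C@H](Cc1cc(Br)c(OCc2ccccc2)cc1OCc1ccccc1)CO | intermediate
8 | (R)-2-(benzyloxy)-3-[2,4-bis(benzyloxy)-5-bromophenyl]propanal | c1ccccc1CO[C@H](Cc1cc(Br)c(OCc2ccccc2)cc1OCc1ccccc1)C=O | intermediate
9 | 1,2,3-tris(benzyloxy)-5-bromobenzene | Brc1cc(OCc2ccccc2)c(OCc2ccccc2)c(OCc2ccccc2)c1 | starting material
10 | [3,4,5-tris(benzyloxy)phenyl]magnesium bromide | Br[Mg]c1cc(OCc2ccccc2)c(OCc2ccccc2)c(OCc2ccccc2)c1 | intermediate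
11 | (1R,2R)-2-(benzyloxy)-3-[2,4-bis(benzyloxy)-5-bromophenyl]-1-[3,4,5-tris(benzyloxy)phenyl]propan-1-ol | O[C@H](c1cc(OCc2ccccc2)c(OCc2ccccc2)c(OCc2ccccc2)c1)[C@H](OCc1ccccc1)Cc1cc(Br)c(OCc2ccccc2)cc1OCc1ccccc1 | intermediate
12 | lithium alkoxide of the aryne from 11 (triple bond between the future C8 and C8a) | [Li]O[C@H](c1cc(OCc2ccccc2)c(OCc2ccccc2)c(OCc2ccccc2)c1)[C@H](OCc1ccccc1)CC1=C(OCc2ccccc2)C=C(OCc2ccccc2)C#C1 | intermediate
13 | (2R,3R)-3,5,7-tris(benzyloxy)-2-[3,4,5-tris(benzyloxy)phenyl]chroman-8-yllithium | [Li]c1c(OCc2ccccc2)cc(OCc2ccccc2)c2c1O[C@H](c1cc(OCc3ccccc3)c(OCc3ccccc3)c(OCc3ccccc3)c1)[C@H](OCc1ccccc1)C2 | intermediate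
14 | (2R,3R)-3,5,7-tris(benzyloxy)-2-[3,4,5-tris(benzyloxy)phenyl]chromane (hexa-O-benzyl-epigallocatechin) | c1c(OCc2ccccc2)cc(OCc2ccccc2)c2c1O[C@H](c1cc(OCc3ccccc3)c(OCc3ccccc3)c(OCc3ccccc3)c1)[C@H](OCc1ccccc1)C2 | intermediate
15 | [4-(benzyloxy)phenyl]magnesium bromide (THF solution) | Br[Mg]c1ccc(OCc2ccccc2)cc1 | starting material
16 | (1R,2R)-2-(benzyloxy)-1-[4-(benzyloxy)phenyl]-3-[2,4-bis(benzyloxy)-5-bromophenyl]propan-1-ol | O[C@H](c1ccc(OCc2ccccc2)cc1)[C@H](OCc1ccccc1)Cc1cc(Br)c(OCc2ccccc2)cc1OCc1ccccc1 | intermediate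
17 | lithium alkoxide of the aryne from 16 | [Li]O[C@H](c1ccc(OCc2ccccc2)cc1)[C@H](OCc1ccccc1)CC1=C(OCc2ccccc2)C=C(OCc2ccccc2)C#C1 | intermediate
18 | (2R,3R)-3,5,7-tris(benzyloxy)-2-[4-(benzyloxy)phenyl]chroman-8-yllithium | [Li]c1c(OCc2ccccc2)cc(OCc2ccccc2)c2c1O[C@H](c1ccc(OCc3ccccc3)cc1)[C@H](OCc1ccccc1)C2 | intermediate
19 | (2R,3R)-3,5,7-tris(benzyloxy)-2-[4-(benzyloxy)phenyl]chromane (tetra-O-benzyl-epiafzelechin) | c1c(OCc2ccccc2)cc(OCc2ccccc2)c2c1O[C@H](c1ccc(OCc3ccccc3)cc1)[C@H](OCc1ccccc1)C2 | intermediate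
20 | 4β-(2-ethoxyethoxy) derivative of 19 (ether trans to the C3 benzyloxy and C2 aryl groups) | c4ccccc4COc1ccc([C@H]2Oc3cc(OCc4ccccc4)cc(OCc4ccccc4)c3[C@H](OCCOCC)[C@H]2OCc4ccccc4)cc1 | intermediate
21 | deca-O-benzyl epiafzelechin-(4β→8)-epigallocatechin, (2R,3R,4R) upper unit and (2R,3R) lower unit | c5ccccc5COc1ccc([C@H]2Oc3cc(OCc5ccccc5)cc(OCc5ccccc5)c3[C@H](c3c(OCc5ccccc5)cc(OCc5ccccc5)c4c3O[C@H](c3cc(OCc5ccccc5)c(OCc5ccccc5)c(OCc5ccccc5)c3)[C@H](OCc5ccccc5)C4)[C@H]2OCc5ccccc5)cc1 | intermediate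
22 | epiafzelechin-(4β→8)-epigallocatechin, (2R,3R,4R)-2-(4-hydroxyphenyl)-4-[(2R,3R)-3,5,7-trihydroxy-2-(3,4,5-trihydroxyphenyl)-3,4-dihydro-2H-chromen-8-yl]-3,4-dihydro-2H-chromene-3,5,7-triol | Oc1ccc([C@H]2Oc3cc(O)cc(O)c3[C@H](c3c(O)cc(O)c4c3O[C@H](c3cc(O)c(O)c(O)c3)[C@H](O)C4)[C@H]2O)cc1 | target

**Totals.** Total step count: 12. Longest linear sequence: 10 steps (steps 1–5, 8, 9, 10, 11, 12).

**Steps most likely to fail**

Step 7 (aryne ring closure). The amide base may metalate C6–H between the two benzyloxy groups or a benzylic OCH2 faster than the C–H next to bromine. Aryne formation would then be slow, and rearrangement of benzyl ethers or addition of the amide to the aryne would erode the material. The fallback closes the same O1–C8a bond by intramolecular nucleophilic aromatic substitution on a fluoroarene; it sets out from 3 and comes back to the route at 14. 1,3,5-Trifluorobenzene is lithiated (n-BuLi, THF, −78 °C) and opens 3 (BF3·OEt2) to give (R)-1-(2,4,6-trifluorophenyl)-3-(trityloxy)propan-2-ol F1. NaH/BnBr gives the benzyl ether (R)-2-[2-(benzyloxy)-3-(trityloxy)propyl]-1,3,5-trifluorobenzene F2, and TsOH/MeOH gives (R)-2-(benzyloxy)-3-(2,4,6-trifluorophenyl)propan-1-ol F3. Dess–Martin oxidation gives (R)-2-(benzyloxy)-3-(2,4,6-trifluorophenyl)propanal F4, and chelation-controlled addition of 10 gives (1R,2R)-2-(benzyloxy)-3-(2,4,6-trifluorophenyl)-1-[3,4,5-tris(benzyloxy)phenyl]propan-1-ol F5. KH in THF/DMF should then let the alkoxide displace an ortho fluoride (addition–elimination, activated by the other fluorines) to give (2R,3R)-3-(benzyloxy)-5,7-difluoro-2-[3,4,5-tris(benzyloxy)phenyl]chromane F6. Sodium benzyloxide (BnOH, NaH, NMP, heat) exchanges the two remaining fluorides to give 14.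

Step 6 (chelation-controlled addition; the same holds for step 8). Incomplete chelation, with THF competing for magnesium, may let Felkin–Anh attack compete and give poor facial selectivity, and the α-benzyloxy aldehyde may epimerise. The fallback sets C1 by reagent-controlled ketone reduction; it sets out from 11 obtained as a mixture of C1 epimers and comes back at 11. Dess–Martin oxidation converges both epimers on (R)-2-(benzyloxy)-3-[2,4-bis(benzyloxy)-5-bromophenyl]-1-[3,4,5-tris(benzyloxy)phenyl]propan-1-one F7. A Corey–Bakshi–Shibata reduction ((R)-Me-CBS oxazaborolidine, BH3·SMe2, THF, −20 °C), with the aryl group as the large substituent, is expected to return the (1R,2R) alcohol 11.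

Step 11 (interflavan coupling). The C4 cation from 20 may be captured by C8 of a second molecule of 20 or of product 21 (oligomerisation), or by C6 of 14 (4→6 isomer). The fallback blocks C8 of the electrophile; it sets out from 19 and comes back at 22. NBS (CH2Cl2, −20 °C) should brominate C8 of 19 to give (2R,3R)-3,5,7-tris(benzyloxy)-2-[4-(benzyloxy)phenyl]-8-bromochromane F8. DDQ/2-ethoxyethanol gives its 4β-(2-ethoxyethoxy) derivative F9, which can no longer act as a nucleophile at C8. Coupling with 14 (1.1 equiv, BF3·OEt2, CH2Cl2, −78 °C) gives the 8-bromo derivative of 21 F10. Hydrogenolysis (H2, Pd(OH)2/C, Et3N, THF/MeOH) removes the bromine together with the ten benzyl groups to give 22.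

**Further compounds**
F1 | step 7 | (R)-1-(2,4,6-trifluorophenyl)-3-(trityloxy)propan-2-ol | O[C@H](Cc1c(F)cc(F)cc1F)COC(c1ccccc1)(c1ccccc1)c1ccccc1
F2 | step 7 | (R)-2-[2-(benzyloxy)-3-(trityloxy)propyl]-1,3,5-trifluorobenzene | c1ccccc1CO[C@H](Cc1c(F)cc(F)cc1F)COC(c1ccccc1)(c1ccccc1)c1ccccc1
F3 | step 7 | (R)-2-(benzyloxy)-3-(2,4,6-trifluorophenyl)propan-1-ol | c1ccccc1CO[C@H](Cc1c(F)cc(F)cc1F)CO
F4 | step 7 | (R)-2-(benzyloxy)-3-(2,4,6-trifluorophenyl)propanal | c1ccccc1CO[C@H](Cc1c(F)cc(F)cc1F)C=O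
F5 | step 7 | (1R,2R)-2-(benzyloxy)-3-(2,4,6-trifluorophenyl)-1-[3,4,5-tris(benzyloxy)phenyl]propan-1-ol | O[C@H](c1cc(OCc2ccccc2)c(OCc2ccccc2)c(OCc2ccccc2)c1)[C@H](OCc1ccccc1)Cc1c(F)cc(F)cc1F
F6 | step 7 | (2R,3R)-3-(benzyloxy)-5,7-difluoro-2-[3,4,5-tris(benzyloxy)phenyl]chromane | Fc1cc(F)c2c(c1)O[C@H](c1cc(OCc3ccccc3)c(OCc3ccccc3)c(OCc3ccccc3)c1)[C@H](OCc1ccccc1)C2
F7 | step 6 | (R)-2-(benzyloxy)-3-[2,4-bis(benzyloxy)-5-bromophenyl]-1-[3,4,5-tris(benzyloxy)phenyl]propan-1-one | O=C(c1cc(OCc2ccccc2)c(OCc2ccccc2)c(OCc2ccccc2)c1)[C@H](OCc1ccccc1)Cc1cc(Br)c(OCc2ccccc2)cc1OCc1ccccc1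
F8 | step 11 | (2R,3R)-3,5,7-tris(benzyloxy)-2-[4-(benzyloxy)phenyl]-8-bromochromane | c4ccccc4COc1ccc([C@H]2Oc3c(Br)c(OCc4ccccc4)cc(OCc4ccccc4)c3C[C@H]2OCc4ccccc4)cc1
F9 | step 11 | 4β-(2-ethoxyethoxy) derivative of F8 (ether trans to the C3 benzyloxy group) | c4ccccc4COc1ccc([C@H]2Oc3c(Br)c(OCc4ccccc4)cc(OCc4ccccc4)c3[C@H](OCCOCC)[C@H]2OCc4ccccc4)cc1
F10 | step 11 | 8-bromo derivative of 21 (bromine on C8 of the upper unit, 4β→8 linkage) | c5ccccc5COc1ccc([C@H]2Oc3c(Br)c(OCc5ccccc5)cc(OCc5ccccc5)c3[C@H](c3c(OCc5ccccc5)cc(OCc5ccccc5)c4c3O[C@H](c3cc(OCc5ccccc5)c(OCc5ccccc5)c(OCc5ccccc5)c3)[C@H](OCc5ccccc5)C4)[C@H]2OCc5ccccc5)cc1
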